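**Plan**

- Ring numbering (target): C1 = methyl-bearing oxirane carbon, C2 = ketone, C3 = senecioyloxy carbon, C4 = side-chain carbon, C5 = CH2, C6 = oxirane CH. Retrosynthesis: remove the two acyl groups and the C3 oxygen (enolate hydroxylation), then the oxirane oxygen (hydroxyl-directed epoxidation of an enone-derived allylic alcohol), then cut C3–C4 and C1–C6 of the carbocycle together.
- Enabling feature: ketone C2 carries two α-carbons, C3 and C1, so C1–C2–C3 is a propionylacetate unit (β-keto ester at C3, phosphorus ylide at C1), while C4–C5–C6 is the β-, α- and carbonyl carbon of an enal. The oxirane C1–C6 bond is the trace of an enone C=C.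
- Forward: side-chain dienal 10 from methyl (R)-glycidate (steps 1–5); keto-ester ylide 18 (steps 6–7); amine-catalysed Michael/Wittig [3+3] annulation builds the only carbocycle (step 8); the ester helper leaves (step 9); the oxirane ring is added (steps 10–12); C3 is oxygenated and both esters are installed (steps 13–16).
- Stereochemistry: the side-chain carbinol is bought with the glycidate; C4 is set by the (S)-prolinol catalyst; the C2 carbinol (Luche), the C1/C6 oxirane (OH-directed) and C3 (enolate face) are relayed from C4 by substrate control.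

Key step: step 8

Remark: the ester-bearing centre of 20 is an epimerisable β-keto ester carbon; it is drawn as the trans isomer and is erased in step 9.

**Route**

Step 1
Reactants: 1 methyl (2R)-oxirane-2-carboxylate; 2 (2-methylprop-1-en-1-yl)magnesium bromide
Product: 3 methyl (2R)-2-hydroxy-5-methylhex-4-enoate
Conditions: CuI (10 mol%), THF, −78 to −30 °C; aq. NH4Cl
Reagents that add atoms: none
Why: Copper-catalysed Grignard opening of the terminal epoxide at its CH2 carbon (SN2) should outrun ester addition at low temperature and leaves the C–O stereocentre of the glycidate untouched, so the (R)-carbinol of the side chain is bought.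

Step 2
Reactants: 3 methyl (2R)-2-hydroxy-5-methylhex-4-enoate
Product: 4 methyl (2R)-2-[(tert-butyldimethylsilyl)oxy]-5-methylhex-4-enoate
Conditions: tert-butyldimethylsilyl chloride, imidazole, DMF, rt
Reagents that add atoms: tert-butyldimethylsilyl chloride, CC(C)(C)[Si](C)(C)Cl
Why: Standard imidazole-promoted silylation of a secondary alcohol should give an ether that survives every basic, reductive and oxidative step up to step 15.

Step 3
Reactants: 4 methyl (2R)-2-[(tert-butyldimethylsilyl)oxy]-5-methylhex-4-enoate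
Product: 6 (3R)-3-[(tert-butyldimethylsilyl)oxy]-6-methylhept-5-en-2-one, via Weinreb amide 5 (not isolated)
Conditions: MeNH(OMe)·HCl, i-PrMgCl, THF, −20 °C; then MeMgBr, −20 to 0 °C; aq. NH4Cl
Reagents that add atoms: methylmagnesium bromide, C[Mg]Br; N,O-dimethylhydroxylamine hydrochloride, CNOC.Cl (its atoms remain only in intermediate 5)
Why: Weinreb ketone synthesis in one pot, in which the magnesium amide converts the ester to the N-methoxy-N-methylamide and the chelated tetrahedral adduct of MeMgBr stops at the ketone stage, should give the methyl ketone without enolising the α-silyloxy centre.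

Step 4
Reactants: 6 (3R)-3-[(tert-butyldimethylsilyl)oxy]-6-methylhept-5-en-2-one
Product: 7 (3R)-3-[(tert-butyldimethylsilyl)oxy]-6-methylhepta-1,5-dien-2-yl trifluoromethanesulfonate
Conditions: KN(SiMe3)2, THF, −78 °C; PhNTf2, −78 to 0 °C
Reagents that add atoms: N-phenylbis(trifluoromethanesulfonimide), O=S(=O)(N(c1ccccc1)S(=O)(=O)C(F)(F)F)C(F)(F)F
Why: Kinetic enolisation by the hindered amide base should occur at the methyl group and not at the hindered silyloxy-bearing carbon, and O-triflation of that enolate gives the 1,1-disubstituted alkenyl triflate with the stereocentre intact.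

Step 5
Reactants: 7 (3R)-3-[(tert-butyldimethylsilyl)oxy]-6-methylhepta-1,5-dien-2-yl trifluoromethanesulfonate; 8 (E)-2-(3,3-diethoxyprop-1-en-1-yl)-4,4,5,5-tetramethyl-1,3,2-dioxaborolane
Product: 10 (2E,5R)-5-[(tert-butyldimethylsilyl)oxy]-8-methyl-4-methylidenenona-2,7-dienal, via diethyl acetal 9 (not isolated)
Conditions: Pd(PPh3)4 (5 mol%), K3PO4, THF/H2O, 50 °C; then PPTS, acetone/H2O, rt
Reagents that add atoms: water, O
Why: Suzuki–Miyaura coupling of an alkenyl triflate with an (E)-alkenylboronate proceeds with retention of alkene geometry, and mild hydrolysis of the allylic acetal should release the (E)-dienal that carries the complete side chain.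

Step 6
Reactants: 11 2,2-dimethyl-1,3-dioxane-4,6-dione (Meldrum's acid); 12 2-bromopropanoyl bromide (racemic); 13 prop-2-en-1-ol
Product: 15 prop-2-en-1-yl 4-bromo-3-oxopentanoate (racemic), via acyl Meldrum's acid 14 (not isolated)
Conditions: pyridine, CH2Cl2, 0 °C; then 13, toluene, 90 °C
Reagents that add atoms: none
Why: C-acylation of Meldrum's acid followed by thermal alcoholysis through the acylketene (Meldrum's acid β-keto ester synthesis) is the standard route to γ-halo-β-keto esters and puts the allyl ester in place without exposing the allyl group to bromine.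

Step 7
Reactants: 15 prop-2-en-1-yl 4-bromo-3-oxopentanoate; 16 triphenylphosphine
Product: 18 prop-2-en-1-yl 3-oxo-4-(triphenyl-λ5-phosphanylidene)pentanoate, via phosphonium bromide 17 (not isolated)
Conditions: toluene, 40 °C; then aq. Na2CO3, CH2Cl2, 0 °C
Reagents that add atoms: none
Why: SN2 quaternisation of the α-bromo ketone and deprotonation of the most acidic C–H (between P+ and C=O) should give the keto-stabilised ylide, the methyl homologue of the well-known 4-(triphenylphosphoranylidene)acetoacetate reagents.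

Step 8
Reactants: 10 (2E,5R)-5-[(tert-butyldimethylsilyl)oxy]-8-methyl-4-methylidenenona-2,7-dienal; 18 prop-2-en-1-yl 3-oxo-4-(triphenyl-λ5-phosphanylidene)pentanoate
Product: 20 prop-2-en-1-yl (1S,6R)-6-{(3R)-3-[(tert-butyldimethylsilyl)oxy]-6-methylhepta-1,5-dien-2-yl}-3-methyl-2-oxocyclohex-3-ene-1-carboxylate, via Michael adduct 19 (not isolated)
Conditions: (S)-2-{bis[3,5-bis(trifluoromethyl)phenyl][(trimethylsilyl)oxy]methyl}pyrrolidine (20 mol%), LiClO4 (20 mol%), DABCO (20 mol%), CHCl3, rt to 40 °C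
Reagents that add atoms: none
Why: The (S)-prolinol silyl ether condenses with dienal 10 to an E, s-trans iminium ion whose one face is covered by the diaryl(silyloxy)methyl group, and the lithium/DABCO-enolised keto-ester methylene of 18 adds 1,4 to the β-carbon from the open face, which forms C3–C4 and, after hydrolysis, aldehyde 19; the stabilised ylide carbon then adds to this aldehyde (6-exo-trig, oxaphosphetane, loss of Ph3P=O) in an intramolecular Wittig olefination that forms C1=C6, whose σ-bond persists as the oxirane C–C bond. The closest known reaction type is the amine/LiClO4/DABCO-catalysed tandem Michael–Wittig cyclohexenone annulation of 4-(triphenylphosphoranylidene)acetoacetates with enals. The six-membered ring is closed by the Wittig step, the Michael step being intermolecular. C4 is set by the catalyst (the 6R centre of 20, the same series as (R)-carvone), whereas the ester-bearing C3 settles as the trans β-keto ester by enolisation and is erased in step 9. The step needs 1,4- and not 1,6-addition on the dienyl iminium ion, which is the usual course for stabilised carbon nucleophiles when the β-carbon is unblocked, and the absence of a γ-hydrogen in 10 rules out dienamine pathways; it also needs Michael addition before any intermolecular Wittig reaction, which the low reactivity of the hindered keto-stabilised ylide toward enals should secure.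

Step 9
Reactants: 20 prop-2-en-1-yl (1S,6R)-6-{(3R)-3-[(tert-butyldimethylsilyl)oxy]-6-methylhepta-1,5-dien-2-yl}-3-methyl-2-oxocyclohex-3-ene-1-carboxylate
Product: 21 (5R)-5-{(3R)-3-[(tert-butyldimethylsilyl)oxy]-6-methylhepta-1,5-dien-2-yl}-2-methylcyclohex-2-en-1-one
Conditions: Pd(PPh3)4 (5 mol%), morpholine, THF, rt
Reagents that add atoms: none
Why: Tsuji–Trost transfer of the allyl group to morpholine frees the β-keto acid, which should decarboxylate at room temperature under neutral conditions, removing the activating group without touching the silyl ether or the alkenes.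

Step 10
Reactants: 21 (5R)-5-{(3R)-3-[(tert-butyldimethylsilyl)oxy]-6-methylhepta-1,5-dien-2-yl}-2-methylcyclohex-2-en-1-one
Product: 22 (1R,5R)-5-{(3R)-3-[(tert-butyldimethylsilyl)oxy]-6-methylhepta-1,5-dien-2-yl}-2-methylcyclohex-2-en-1-ol
Conditions: NaBH4, CeCl3·7H2O, MeOH, −78 °C
Reagents that add atoms: none
Why: Luche 1,2-reduction with axial hydride delivery to the enone half-chair (side chain pseudo-equatorial) should give the pseudo-equatorial alcohol cis to the C4 substituent, as in the reduction of carvone to cis-carveol.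

Step 11
Reactants: 22 (1R,5R)-5-{(3R)-3-[(tert-butyldimethylsilyl)oxy]-6-methylhepta-1,5-dien-2-yl}-2-methylcyclohex-2-en-1-ol
Product: 23 (1R,2R,4S,6S)-4-{(3R)-3-[(tert-butyldimethylsilyl)oxy]-6-methylhepta-1,5-dien-2-yl}-1-methyl-7-oxabicyclo[4.1.0]heptan-2-ol
Conditions: VO(acac)2 (5 mol%), t-BuOOH, CH2Cl2, 0 °C to rt
Reagents that add atoms: tert-butyl hydroperoxide, CC(C)(C)OO
Why: Hydroxyl-directed vanadium-catalysed epoxidation delivers the peroxide oxygen to the ring alkene on the face of the allylic hydroxyl group, which sets C1 and C6 with the oxirane cis to the side chain, while the undirected side-chain alkenes (silyl-protected allylic ether, isolated trisubstituted alkene) should be left alone.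

Step 12
Reactants: 23 (1R,2R,4S,6S)-4-{(3R)-3-[(tert-butyldimethylsilyl)oxy]-6-methylhepta-1,5-dien-2-yl}-1-methyl-7-oxabicyclo[4.1.0]heptan-2-ol
Product: 24 (1S,4R,6S)-4-{(3R)-3-[(tert-butyldimethylsilyl)oxy]-6-methylhepta-1,5-dien-2-yl}-1-methyl-7-oxabicyclo[4.1.0]heptan-2-one
Conditions: Dess–Martin periodinane, pyridine, CH2Cl2, 0 °C to rt
Reagents that add atoms: none
Why: Dess–Martin oxidation of the epoxy alcohol under buffered, non-epimerising conditions should return the ketone with the cis-oxirane in place.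

Step 13
Reactants: 24 (1S,4R,6S)-4-{(3R)-3-[(tert-butyldimethylsilyl)oxy]-6-methylhepta-1,5-dien-2-yl}-1-methyl-7-oxabicyclo[4.1.0]heptan-2-one
Product: 25 (1S,3S,4S,6S)-4-{(3R)-3-[(tert-butyldimethylsilyl)oxy]-6-methylhepta-1,5-dien-2-yl}-3-hydroxy-1-methyl-7-oxabicyclo[4.1.0]heptan-2-one
Conditions: KN(SiMe3)2, THF, −78 °C; 2-(benzenesulfonyl)-3-phenyloxaziridine, −78 °C; aq. NH4Cl
Reagents that add atoms: 2-(benzenesulfonyl)-3-phenyloxaziridine, O=S(=O)(N1OC1c1ccccc1)c1ccccc1
Why: Davis enolate hydroxylation, in which only C3 can be enolised (C1 is quaternary) and the oxaziridine oxygen should be transferred to the potassium enolate on the face opposite the adjacent C4 side chain and the oxirane oxygen, giving the trans (diequatorial) ketol.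

Step 14
Reactants: 25 (1S,3S,4S,6S)-4-{(3R)-3-[(tert-butyldimethylsilyl)oxy]-6-methylhepta-1,5-dien-2-yl}-3-hydroxy-1-methyl-7-oxabicyclo[4.1.0]heptan-2-one
Product: 26 (1S,3S,4S,6S)-4-{(3R)-3-[(tert-butyldimethylsilyl)oxy]-6-methylhepta-1,5-dien-2-yl}-1-methyl-2-oxo-7-oxabicyclo[4.1.0]heptan-3-yl 3-methylbut-2-enoate
Conditions: 3-methylbut-2-enoyl chloride, pyridine, DMAP (cat.), CH2Cl2, 0 °C
Reagents that add atoms: 3-methylbut-2-enoyl chloride, CC(C)=CC(Cl)=O
Why: DMAP-catalysed acylation of the secondary ketol with the acid chloride and the weak base pyridine should give the senecioate without deconjugating the acyl group, and any epimerisation at C3 would converge on the more stable trans isomer.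

Step 15
Reactants: 26 (1S,3S,4S,6S)-4-{(3R)-3-[(tert-butyldimethylsilyl)oxy]-6-methylhepta-1,5-dien-2-yl}-1-methyl-2-oxo-7-oxabicyclo[4.1.0]heptan-3-yl 3-methylbut-2-enoate
Product: 27 (1S,3S,4S,6S)-4-[(3R)-3-hydroxy-6-methylhepta-1,5-dien-2-yl]-1-methyl-2-oxo-7-oxabicyclo[4.1.0]heptan-3-yl 3-methylbut-2-enoate
Conditions: HF·pyridine, pyridine, THF, 0 °C to rt
Reagents that add atoms: none
Why: Fluoride-mediated desilylation under pyridine-buffered, non-basic conditions should free the side-chain alcohol while the electron-poor α,β-epoxy ketone and the ketol ester are tolerated.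

Step 16
Reactants: 27 (1S,3S,4S,6S)-4-[(3R)-3-hydroxy-6-methylhepta-1,5-dien-2-yl]-1-methyl-2-oxo-7-oxabicyclo[4.1.0]heptan-3-yl 3-methylbut-2-enoate
Product: 28 (1S,3S,4S,6S)-4-[(3R)-3-acetoxy-6-methylhepta-1,5-dien-2-yl]-1-methyl-2-oxo-7-oxabicyclo[4.1.0]heptan-3-yl 3-methylbut-2-enoate (CNP0168401.1)
Conditions: Ac2O, pyridine, DMAP (cat.), CH2Cl2, 0 °C
Reagents that add atoms: acetic anhydride, CC(=O)OC(C)=O
Why: DMAP-catalysed acetylation of the only free hydroxyl group should complete the target with all five stereocentres untouched.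

**Compound list**

1 | methyl (2R)-oxirane-2-carboxylate | COC(=O)[C@H]1CO1 | starting material
2 | (2-methylprop-1-en-1-yl)magnesium bromide | CC(C)=C[Mg]Br | starting material
3 | methyl (2R)-2-hydroxy-5-methylhex-4-enoate | COC(=O)[C@@H](CC=C(C)C)O | intermediate
4 | methyl (2R)-2-[(tert-butyldimethylsilyl)oxy]-5-methylhex-4-enoate | COC(=O)[C@@H](CC=C(C)C)O[Si](C)(C)C(C)(C)C | intermediate
5 | (2R)-2-[(tert-butyldimethylsilyl)oxy]-N-methoxy-N,5-dimethylhex-4-enamide | CON(C)C(=O)[C@@H](CC=C(C)C)O[Si](C)(C)C(C)(C)C | intermediate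
6 | (3R)-3-[(tert-butyldimethylsilyl)oxy]-6-methylhept-5-en-2-one | CC(=O)[C@@H](CC=C(C)C)O[Si](C)(C)C(C)(C)C | intermediate
7 | (3R)-3-[(tert-butyldimethylsilyl)oxy]-6-methylhepta-1,5-dien-2-yl trifluoromethanesulfonate | C=C(OS(=O)(=O)C(F)(F)F)[C@@H](CC=C(C)C)O[Si](C)(C)C(C)(C)C | intermediate
8 | (E)-2-(3,3-diethoxyprop-1-en-1-yl)-4,4,5,5-tetramethyl-1,3,2-dioxaborolane | CCOC(OCC)/C=C/B1OC(C)(C)C(C)(C)O1 | starting material
9 | (2E,5R)-5-[(tert-butyldimethylsilyl)oxy]-1,1-diethoxy-8-methyl-4-methylidenenona-2,7-diene | CCOC(OCC)/C=C/C(=C)[C@@H](CC=C(C)C)O[Si](C)(C)C(C)(C)C | intermediate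
10 | (2E,5R)-5-[(tert-butyldimethylsilyl)oxy]-8-methyl-4-methylidenenona-2,7-dienal | O=C/C=C/C(=C)[C@@H](CC=C(C)C)O[Si](C)(C)C(C)(C)C | intermediate
11 | 2,2-dimethyl-1,3-dioxane-4,6-dione | CC1(C)OC(=O)CC(=O)O1 | starting material
12 | 2-bromopropanoyl bromide (racemic) | CC(Br)C(=O)Br | starting material
13 | prop-2-en-1-ol | C=CCO | starting material
14 | 5-(2-bromopropanoyl)-2,2-dimethyl-1,3-dioxane-4,6-dione | CC(Br)C(=O)C1C(=O)OC(C)(C)OC1=O | intermediate
15 | prop-2-en-1-yl 4-bromo-3-oxopentanoate (racemic) | C=CCOC(=O)CC(=O)C(C)Br | intermediate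
16 | triphenylphosphine | c1ccc(cc1)P(c1ccccc1)c1ccccc1 | starting material
17 | [5-oxo-5-(prop-2-en-1-yloxy)-3-oxopentan-2-yl]triphenylphosphonium bromide | C=CCOC(=O)CC(=O)C(C)[P+](c1ccccc1)(c1ccccc1)c1ccccc1.[Br-] | intermediate
18 | prop-2-en-1-yl 3-oxo-4-(triphenyl-λ5-phosphanylidene)pentanoate | C=CCOC(=O)CC(=O)C(C)=P(c1ccccc1)(c1ccccc1)c1ccccc1 | intermediate
19 | prop-2-en-1-yl 2-{(3R,5R)-5-[(tert-butyldimethylsilyl)oxy]-8-methyl-4-methylidene-1-oxonon-7-en-3-yl}-3-oxo-4-(triphenyl-λ5-phosphanylidene)pentanoate | C=C([C@@H](CC=C(C)C)O[Si](C)(C)C(C)(C)C)[C@H](CC=O)C(C(=O)OCC=C)C(=O)C(C)=P(c1ccccc1)(c1ccccc1)c1ccccc1 | intermediate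
20 | prop-2-en-1-yl (1S,6R)-6-{(3R)-3-[(tert-butyldimethylsilyl)oxy]-6-methylhepta-1,5-dien-2-yl}-3-methyl-2-oxocyclohex-3-ene-1-carboxylate | C=C([C@@H](CC=C(C)C)O[Si](C)(C)C(C)(C)C)[C@@H]1CC=C(C)C(=O)[C@H]1C(=O)OCC=C | intermediate
21 | (5R)-5-{(3R)-3-[(tert-butyldimethylsilyl)oxy]-6-methylhepta-1,5-dien-2-yl}-2-methylcyclohex-2-en-1-one | C=C([C@@H](CC=C(C)C)O[Si](C)(C)C(C)(C)C)[C@@H]1CC=C(C)C(=O)C1 | intermediate
22 | (1R,5R)-5-{(3R)-3-[(tert-butyldimethylsilyl)oxy]-6-methylhepta-1,5-dien-2-yl}-2-methylcyclohex-2-en-1-ol | C=C([C@@H](CC=C(C)C)O[Si](C)(C)C(C)(C)C)[C@@H]1CC=C(C)[C@H](O)C1 | intermediate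
23 | (1R,2R,4S,6S)-4-{(3R)-3-[(tert-butyldimethylsilyl)oxy]-6-methylhepta-1,5-dien-2-yl}-1-methyl-7-oxabicyclo[4.1.0]heptan-2-ol | C=C([C@@H](CC=C(C)C)O[Si](C)(C)C(C)(C)C)[C@@H]1C[C@@H]2O[C@]2(C)[C@H](O)C1 | intermediate
24 | (1S,4R,6S)-4-{(3R)-3-[(tert-butyldimethylsilyl)oxy]-6-methylhepta-1,5-dien-2-yl}-1-methyl-7-oxabicyclo[4.1.0]heptan-2-one | C=C([C@@H](CC=C(C)C)O[Si](C)(C)C(C)(C)C)[C@@H]1C[C@@H]2O[C@]2(C)C(=O)C1 | intermediate
25 | (1S,3S,4S,6S)-4-{(3R)-3-[(tert-butyldimethylsilyl)oxy]-6-methylhepta-1,5-dien-2-yl}-3-hydroxy-1-methyl-7-oxabicyclo[4.1.0]heptan-2-one | C=C([C@@H](CC=C(C)C)O[Si](C)(C)C(C)(C)C)[C@@H]1C[C@@H]2O[C@]2(C)C(=O)[C@H]1O | intermediate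
26 | (1S,3S,4S,6S)-4-{(3R)-3-[(tert-butyldimethylsilyl)oxy]-6-methylhepta-1,5-dien-2-yl}-1-methyl-2-oxo-7-oxabicyclo[4.1.0]heptan-3-yl 3-methylbut-2-enoate | C=C([C@@H](CC=C(C)C)O[Si](C)(C)C(C)(C)C)[C@@H]1C[C@@H]2O[C@]2(C)C(=O)[C@H]1OC(=O)C=C(C)C | intermediate
27 | (1S,3S,4S,6S)-4-[(3R)-3-hydroxy-6-methylhepta-1,5-dien-2-yl]-1-methyl-2-oxo-7-oxabicyclo[4.1.0]heptan-3-yl 3-methylbut-2-enoate | C=C([C@@H](CC=C(C)C)O)[C@@H]1C[C@@H]2O[C@]2(C)C(=O)[C@H]1OC(=O)C=C(C)C | intermediate
28 | (1S,3S,4S,6S)-4-[(3R)-3-acetoxy-6-methylhepta-1,5-dien-2-yl]-1-methyl-2-oxo-7-oxabicyclo[4.1.0]heptan-3-yl 3-methylbut-2-enoate | C=C([C@@H](CC=C(C)C)OC(C)=O)[C@@H]1C[C@@H]2O[C@]2(C)C(=O)[C@H]1OC(=O)C=C(C)C | target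

**Count and risks**

Total step count: 16. Longest linear sequence: 14 steps (steps 1–5 and 8–16, from methyl (R)-glycidate).

Steps most likely to fail:

1. Step 8. The keto ester may add 1,6 to the terminal methylidene carbon of the dienyl iminium ion instead of 1,4, or ring closure of the hindered methyl-substituted ylide may be so slow that uncatalysed background addition and intermolecular olefination erode regio- and enantiocontrol. Fallback, setting out from 7 and coming back at 21: Miyaura borylation of triflate 7 (B2pin2, PdCl2(PPh3)2, PPh3, KOPh, toluene, 50 °C) would give the alkenylboronate F1. Rhodium-catalysed asymmetric 1,4-addition of F1 to commercial 6-methylcyclohex-2-en-1-one ([Rh(OH)(cod)]2, (R)-BINAP, aqueous dioxane) would give the 5-alkenyl-2-methylcyclohexanone F2, with C4 (target numbering) set by the ligand and the methyl-bearing centre left as a mixture. Thermodynamic enolisation (Me3SiCl, NaI, Et3N, MeCN) would give the more substituted silyl enol ether F3, and Saegusa–Ito dehydrogenation (Pd(OAc)2, MeCN) would then deliver enone 21, which enters step 10.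

2. Step 13. Oxygen may be transferred to the wrong face of the epoxy-ketone enolate, or the strongly basic conditions may degrade the substrate (opening of the oxirane, self-condensation, ketol shift after hydroxylation). Fallback, setting out from 21 and coming back at 26: the oxygen is introduced before the oxirane exists. The cross-conjugated potassium enolate of enone 21 (KN(SiMe3)2, THF, −78 °C) would be hydroxylated with the same oxaziridine anti to the side chain to give the trans hydroxy enone F4. Acylation with 3-methylbut-2-enoyl chloride (pyridine, DMAP) would give the senecioate F5, Luche reduction the cis allylic alcohol F6, and VO(acac)2/t-BuOOH the epoxy alcohol F7. Dess–Martin oxidation would then give 26, which enters step 15.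

3. Step 15. Removal of the hindered allylic silyl ether may be slow enough for fluoride or acid to open the oxirane, epimerise C3 or shift the senecioyl group. Fallback, setting out from 24 and coming back at 28: the silyl group is exchanged for the final acetate before the sensitive ketol ester is made. Buffered desilylation of 24 (Bu4NF, AcOH, THF) would give the alcohol F8 and acetylation (Ac2O, pyridine, DMAP) the acetate F9. Ketone-selective deprotonation (KN(SiMe3)2, 1.05 equiv, −78 °C) and oxaziridine hydroxylation would give the ketol F10, and acylation with 3-methylbut-2-enoyl chloride (pyridine, DMAP) would give the target 28 directly.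

**Further compounds**

F1 | step 8 | tert-butyl(dimethyl){[(3R)-6-methyl-2-(4,4,5,5-tetramethyl-1,3,2-dioxaborolan-2-yl)hepta-1,5-dien-3-yl]oxy}silane | C=C(B1OC(C)(C)C(C)(C)O1)[C@@H](CC=C(C)C)O[Si](C)(C)C(C)(C)C
F2 | step 8 | (5R)-5-{(3R)-3-[(tert-butyldimethylsilyl)oxy]-6-methylhepta-1,5-dien-2-yl}-2-methylcyclohexan-1-one (mixture at C2) | C=C([C@@H](CC=C(C)C)O[Si](C)(C)C(C)(C)C)[C@@H]1CCC(C)C(=O)C1
F3 | step 8 | {[(5R)-5-{(3R)-3-[(tert-butyldimethylsilyl)oxy]-6-methylhepta-1,5-dien-2-yl}-2-methylcyclohex-1-en-1-yl]oxy}trimethylsilane | C=C([C@@H](CC=C(C)C)O[Si](C)(C)C(C)(C)C)[C@@H]1CCC(C)=C(O[Si](C)(C)C)C1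
F4 | step 13 | (5S,6S)-5-{(3R)-3-[(tert-butyldimethylsilyl)oxy]-6-methylhepta-1,5-dien-2-yl}-6-hydroxy-2-methylcyclohex-2-en-1-one | C=C([C@@H](CC=C(C)C)O[Si](C)(C)C(C)(C)C)[C@@H]1CC=C(C)C(=O)[C@H]1O
F5 | step 13 | (1S,6S)-6-{(3R)-3-[(tert-butyldimethylsilyl)oxy]-6-methylhepta-1,5-dien-2-yl}-3-methyl-2-oxocyclohex-3-en-1-yl 3-methylbut-2-enoate | C=C([C@@H](CC=C(C)C)O[Si](C)(C)C(C)(C)C)[C@@H]1CC=C(C)C(=O)[C@H]1OC(=O)C=C(C)C
F6 | step 13 | (1S,2S,6S)-6-{(3R)-3-[(tert-butyldimethylsilyl)oxy]-6-methylhepta-1,5-dien-2-yl}-2-hydroxy-3-methylcyclohex-3-en-1-yl 3-methylbut-2-enoate | C=C([C@@H](CC=C(C)C)O[Si](C)(C)C(C)(C)C)[C@@H]1CC=C(C)[C@H](O)[C@H]1OC(=O)C=C(C)C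
F7 | step 13 | (1R,2R,3S,4S,6S)-4-{(3R)-3-[(tert-butyldimethylsilyl)oxy]-6-methylhepta-1,5-dien-2-yl}-2-hydroxy-1-methyl-7-oxabicyclo[4.1.0]heptan-3-yl 3-methylbut-2-enoate | C=C([C@@H](CC=C(C)C)O[Si](C)(C)C(C)(C)C)[C@@H]1C[C@@H]2O[C@]2(C)[C@H](O)[C@H]1OC(=O)C=C(C)C
F8 | step 15 | (1S,4R,6S)-4-[(3R)-3-hydroxy-6-methylhepta-1,5-dien-2-yl]-1-methyl-7-oxabicyclo[4.1.0]heptan-2-one | C=C([C@@H](CC=C(C)C)O)[C@@H]1C[C@@H]2O[C@]2(C)C(=O)C1
F9 | step 15 | (1S,4R,6S)-4-[(3R)-3-acetoxy-6-methylhepta-1,5-dien-2-yl]-1-methyl-7-oxabicyclo[4.1.0]heptan-2-one | C=C([C@@H](CC=C(C)C)OC(C)=O)[C@@H]1C[C@@H]2O[C@]2(C)C(=O)C1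
F10 | step 15 | (1S,3S,4S,6S)-4-[(3R)-3-acetoxy-6-methylhepta-1,5-dien-2-yl]-3-hydroxy-1-methyl-7-oxabicyclo[4.1.0]heptan-2-one | C=C([C@@H](CC=C(C)C)OC(C)=O)[C@@H]1C[C@@H]2O[C@]2(C)C(=O)[C@H]1O
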